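**Retrosynthetic overview**
- The target ⇐ its deca-O-methyl ether with both dihydrobenzofurans cis: one BBr3 operation removes ten methyl groups and turns C2 and C2′ to trans; C3 and C3′ are untouched.
- Both dihydrofuran rings (bonds C2–C3 and C2′–C3′) ⇐ one acyclic bis(diaryldiazomethane), by a twofold catalyst-controlled rhodium-carbene 1,5 C–H insertion into the two ArO–CH2Ar ethers. Rings 1 and 2 close in the same operation; no other ring is made in the route.
- Bis(diazo) compound ⇐ bis-hydrazone ⇐ diketone ⇐ Mitsunobu ether union of an ortho-hydroxy benzophenone (stilbene half) with a benzylic alcohol (central half).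
- Stilbene half ⇐ Horner–Wadsworth–Emmons olefination, Br/Li exchange–Weinreb acylation, chelation-directed mono-demethylation. Central half ⇐ bromination, Mitsunobu, carbonylative Suzuki coupling, aldehyde reduction.

Assumption: Rh2(R-PTAD)4 (PTAD = (1-adamantyl)(phthalimido)acetate) is taken to give the R configuration at both carbene-derived carbons; if a model insertion shows the opposite sense, Rh2(S-PTAD)4 is used and nothing else changes.

Locants: ring 1 is the dihydrofuran whose C2 carries the 2,4-dioxygenated phenyl and whose C3 carries a 3,5-dioxygenated phenyl. Ring 2 is the dihydrofuran fused to the styryl-bearing arene; its C2′ carries the ring-1 benzofuran (through C5) and its C3′ the other 3,5-dioxygenated phenyl. The target is 2R,3R,2′R,3′R, both rings trans.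

**Route**

Step 1
Reactants: 1 2,4-dimethoxybenzyl alcohol
Product: 2 diethyl (2,4-dimethoxybenzyl)phosphonate
Conditions: P(OEt)3 (3 equiv), ZnI2 (1.5 equiv), THF, 66 °C
Reagents that add atoms: triethyl phosphite, CCOP(OCC)OCC
Why: ZnI2 activates the benzylic C–O bond of this electron-rich alcohol and phosphorus takes its place in a Michaelis–Arbuzov-type direct alcohol-to-phosphonate conversion, which is known to work best for donor-substituted benzylic alcohols.

Step 2
Reactants: 2 diethyl (2,4-dimethoxybenzyl)phosphonate; 3 4-bromo-3,5-dimethoxybenzaldehyde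
Product: 4 (E)-2-bromo-5-[2-(2,4-dimethoxyphenyl)ethenyl]-1,3-dimethoxybenzene
Conditions: KOtBu, THF, 0 °C → rt
Reagents that add atoms: none
Why: Horner–Wadsworth–Emmons olefination of an aromatic aldehyde with a benzylic phosphonate anion gives the E-stilbene because elimination runs through the less crowded anti arrangement of the two aryl groups.

Step 3
Reactants: 4 (E)-2-bromo-5-[2-(2,4-dimethoxyphenyl)ethenyl]-1,3-dimethoxybenzene; 5 N,3,5-trimethoxy-N-methylbenzamide
Product: 7 [4-[(E)-2-(2,4-dimethoxyphenyl)ethenyl]-2,6-dimethoxyphenyl](3,5-dimethoxyphenyl)methanone, via aryllithium 6 (not isolated)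
Conditions: n-BuLi, THF, −78 °C; then 5, −78 → 0 °C; aq. HCl (1 M) quench
Reagents that add atoms: none
Why: Bromine–lithium exchange is fast and site-specific at −78 °C for the bromide flanked by two methoxy groups, and the Weinreb amide stops the addition at the ketone stage (Weinreb ketone synthesis).

Step 4
Reactants: 7 [4-[(E)-2-(2,4-dimethoxyphenyl)ethenyl]-2,6-dimethoxyphenyl](3,5-dimethoxyphenyl)methanone
Product: 8 [4-[(E)-2-(2,4-dimethoxyphenyl)ethenyl]-2-hydroxy-6-methoxyphenyl](3,5-dimethoxyphenyl)methanone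
Conditions: BCl3 (1.5 equiv), CH2Cl2, −78 → 0 °C; H2O
Reagents that add atoms: none
Why: Chelation-directed ortho-demethylation: BCl3 bound to the ketone cleaves only a methoxy group that can close a six-membered boron chelate, the two ortho methoxy groups are equivalent, the chelate formed after the first cleavage stops the second, and the six non-chelating methyl ethers and the stilbene are left alone at this temperature.

Step 5
Reactants: 9 4-hydroxy-2-methoxybenzaldehyde
Product: 10 5-bromo-4-hydroxy-2-methoxybenzaldehyde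
Conditions: NBS (1.0 equiv), MeCN, 0 °C → rt
Reagents that add atoms: N-bromosuccinimide, O=C1CCC(=O)N1Br
Why: Electrophilic aromatic bromination goes to C5, the unhindered position that is ortho to the free hydroxyl and para to the methoxy group.

Step 6
Reactants: 10 5-bromo-4-hydroxy-2-methoxybenzaldehyde; 1 2,4-dimethoxybenzyl alcohol
Product: 11 5-bromo-4-[(2,4-dimethoxybenzyl)oxy]-2-methoxybenzaldehyde
Conditions: PPh3, DIAD, THF, 0 °C → rt
Reagents that add atoms: none
Why: Mitsunobu etherification of the acidic phenol (para to the aldehyde, ortho to bromine) with a primary benzylic alcohol installs the acid-labile 2,4-dimethoxybenzyl ether under neutral conditions.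

Step 7
Reactants: 11 5-bromo-4-[(2,4-dimethoxybenzyl)oxy]-2-methoxybenzaldehyde; 12 3,5-dimethoxyphenylboronic acid
Product: 13 5-(3,5-dimethoxybenzoyl)-4-[(2,4-dimethoxybenzyl)oxy]-2-methoxybenzaldehyde
Conditions: CO (5 bar), Pd(OAc)2 (2 mol %), PAd2(n-Bu) (6 mol %), TMEDA, toluene, 100 °C
Reagents that add atoms: carbon monoxide, [C-]#[O+]
Why: Carbonylative Suzuki–Miyaura coupling (oxidative addition, CO insertion, transmetalation, reductive elimination) gives the diaryl ketone directly and tolerates the aldehyde and the benzyl ether.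

Step 8
Reactants: 13 5-(3,5-dimethoxybenzoyl)-4-[(2,4-dimethoxybenzyl)oxy]-2-methoxybenzaldehyde
Product: 14 [2-[(2,4-dimethoxybenzyl)oxy]-5-(hydroxymethyl)-4-methoxyphenyl](3,5-dimethoxyphenyl)methanone
Conditions: NaBH4, EtOH/CH2Cl2 (3:7), −78 °C
Reagents that add atoms: none
Why: Chemoselective hydride reduction: at −78 °C NaBH4 reduces the aldehyde much faster than the hindered, donor-substituted diaryl ketone.

Step 9
Reactants: 8 [4-[(E)-2-(2,4-dimethoxyphenyl)ethenyl]-2-hydroxy-6-methoxyphenyl](3,5-dimethoxyphenyl)methanone; 14 [2-[(2,4-dimethoxybenzyl)oxy]-5-(hydroxymethyl)-4-methoxyphenyl](3,5-dimethoxyphenyl)methanone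
Product: 15 [2-[[5-(3,5-dimethoxybenzoyl)-4-[(2,4-dimethoxybenzyl)oxy]-2-methoxybenzyl]oxy]-4-[(E)-2-(2,4-dimethoxyphenyl)ethenyl]-6-methoxyphenyl](3,5-dimethoxyphenyl)methanone
Conditions: PPh3, DIAD, THF, 0 °C → rt
Reagents that add atoms: none
Why: Mitsunobu etherification joins the two halves, since the hydrogen-bonded ortho-hydroxy ketone is acidic enough and the primary benzylic alcohol is readily activated; this creates the second ArO–CH2Ar ether needed for the key step.

Step 10
Reactants: 15 diketone (name as in step 9)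
Product: 16 bis-hydrazone of 15 (both C=O replaced by C=N–NH2)
Conditions: N2H4·H2O (excess), AcOH (cat.), n-BuOH, 115 °C, sealed tube, argon
Reagents that add atoms: hydrazine (used as the monohydrate), NN
Why: Hydrazone formation at both diaryl ketones is driven by excess hydrazine and heat; diaryl ketone hydrazones do not readily go on to azines, nothing else in 15 is electrophilic, and air is excluded so that no diimide forms to reduce the stilbene.

Step 11
Reactants: 16 bis-hydrazone of 15
Product: 18 (2S,3R,2′S,3′R)-deca-O-methyl-2,2′-di-epi derivative of the target (both dihydrobenzofuran rings cis), via bis(diazo) compound 17 (not isolated)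
Conditions: MnO2, CH2Cl2, 0 °C; filter; Rh2(R-PTAD)4 (2 mol %), CH2Cl2 (0.01 M), 0 °C → rt
Reagents that add atoms: none
Why: Proposed new method: a twofold version of the known enantioselective intramolecular 1,5 C–H insertion of donor/donor rhodium carbenes made from hydrazones with MnO2 (closest known reaction: the single insertion of ortho-benzyloxy diaryl diazomethanes to cis-2,3-diaryl-2,3-dihydrobenzofurans); each carbene reaches only its own ArO–CH2Ar hydrogen through a five-membered transition state (hydride shift to the carbene carbon, then C–C closure on the oxocarbenium ion inside the chiral pocket), so rings 1 and 2 close independently, the catalyst fixes C3 and C3′ as R, the kinetic closure places C2 and C2′ cis to them (S), and the methoxy C–H, the stilbene and the distant second carbene cannot compete with the activated benzylic ether C–H.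

Step 12
Reactants: 18 (2S,3R,2′S,3′R)-deca-O-methyl-2,2′-di-epi derivative of the target
Product: 19 target
Conditions: BBr3 (30 equiv), CH2Cl2, −78 °C → rt; MeOH then H2O, 0 °C
Reagents that add atoms: none
Why: Lewis-acid ether cleavage removes all ten aryl methyl groups, and reversible ionisation of the benzylic C2–O and C2′–O bonds to cations stabilised by ortho and para oxygen, followed by re-closure, brings C2 and C2′ to the thermodynamically preferred trans arrangement (R), while C3 and C3′ have no ionisable bond and keep the R configuration set in step 11.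

**Compound list**

1 | 2,4-dimethoxybenzyl alcohol | COc1ccc(CO)c(OC)c1 | starting material
2 | diethyl (2,4-dimethoxybenzyl)phosphonate | CCOP(=O)(OCC)Cc1ccc(OC)cc1OC | intermediate
3 | 4-bromo-3,5-dimethoxybenzaldehyde | COc1cc(C=O)cc(OC)c1Br | starting material
4 | (E)-2-bromo-5-[2-(2,4-dimethoxyphenyl)ethenyl]-1,3-dimethoxybenzene | COc1ccc(/C=C/c2cc(OC)c(Br)c(OC)c2)c(OC)c1 | intermediate
5 | N,3,5-trimethoxy-N-methylbenzamide | CON(C)C(=O)c1cc(OC)cc(OC)c1 | starting material
6 | [4-[(E)-2-(2,4-dimethoxyphenyl)ethenyl]-2,6-dimethoxyphenyl]lithium | COc1ccc(/C=C/c2cc(OC)c([Li])c(OC)c2)c(OC)c1 | intermediate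
7 | [4-[(E)-2-(2,4-dimethoxyphenyl)ethenyl]-2,6-dimethoxyphenyl](3,5-dimethoxyphenyl)methanone | COc1ccc(/C=C/c2cc(OC)c(C(=O)c3cc(OC)cc(OC)c3)c(OC)c2)c(OC)c1 | intermediate
8 | [4-[(E)-2-(2,4-dimethoxyphenyl)ethenyl]-2-hydroxy-6-methoxyphenyl](3,5-dimethoxyphenyl)methanone | COc1ccc(/C=C/c2cc(O)c(C(=O)c3cc(OC)cc(OC)c3)c(OC)c2)c(OC)c1 | intermediate
9 | 4-hydroxy-2-methoxybenzaldehyde | COc1cc(O)ccc1C=O | starting material
10 | 5-bromo-4-hydroxy-2-methoxybenzaldehyde | COc1cc(O)c(Br)cc1C=O | intermediate
11 | 5-bromo-4-[(2,4-dimethoxybenzyl)oxy]-2-methoxybenzaldehyde | COc1ccc(COc2cc(OC)c(C=O)cc2Br)c(OC)c1 | intermediate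
12 | 3,5-dimethoxyphenylboronic acid | COc1cc(OC)cc(B(O)O)c1 | starting material
13 | 5-(3,5-dimethoxybenzoyl)-4-[(2,4-dimethoxybenzyl)oxy]-2-methoxybenzaldehyde | COc1ccc(COc2cc(OC)c(C=O)cc2C(=O)c2cc(OC)cc(OC)c2)c(OC)c1 | intermediate
14 | [2-[(2,4-dimethoxybenzyl)oxy]-5-(hydroxymethyl)-4-methoxyphenyl](3,5-dimethoxyphenyl)methanone | COc1ccc(COc2cc(OC)c(CO)cc2C(=O)c2cc(OC)cc(OC)c2)c(OC)c1 | intermediate
15 | [2-[[5-(3,5-dimethoxybenzoyl)-4-[(2,4-dimethoxybenzyl)oxy]-2-methoxybenzyl]oxy]-4-[(E)-2-(2,4-dimethoxyphenyl)ethenyl]-6-methoxyphenyl](3,5-dimethoxyphenyl)methanone | COc1ccc(/C=C/c2cc(OCc3cc(C(=O)c4cc(OC)cc(OC)c4)c(OCc4ccc(OC)cc4OC)cc3OC)c(C(=O)c3cc(OC)cc(OC)c3)c(OC)c2)c(OC)c1 | intermediate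
16 | bis-hydrazone of 15 (both C=O replaced by C=N–NH2) | COc1ccc(/C=C/c2cc(OCc3cc(C(=NN)c4cc(OC)cc(OC)c4)c(OCc4ccc(OC)cc4OC)cc3OC)c(C(=NN)c3cc(OC)cc(OC)c3)c(OC)c2)c(OC)c1 | intermediate
17 | bis(diazo) compound from 16 (both C=N–NH2 replaced by C=N2) | COc1ccc(/C=C/c2cc(OCc3cc(C(=[N+]=[N-])c4cc(OC)cc(OC)c4)c(OCc4ccc(OC)cc4OC)cc3OC)c(C(=[N+]=[N-])c3cc(OC)cc(OC)c3)c(OC)c2)c(OC)c1 | intermediate
18 | (2S,3R,2′S,3′R)-deca-O-methyl-2,2′-di-epi derivative of the target (both dihydrobenzofuran rings cis) | COc1cc(OC)cc([C@@H]2c3cc([C@H]4Oc5cc(/C=C/c6ccc(OC)cc6OC)cc(OC)c5[C@H]4c4cc(OC)cc(OC)c4)c(OC)cc3O[C@@H]2c2ccc(OC)cc2OC)c1 | intermediate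
19 | target (2R,3R,2′R,3′R; both dihydrobenzofuran rings trans) | Oc1cc(O)cc([C@@H]2c3cc([C@@H]4Oc5cc(/C=C/c6ccc(O)cc6O)cc(O)c5[C@H]4c4cc(O)cc(O)c4)c(O)cc3O[C@H]2c2ccc(O)cc2O)c1 | target

**Step count**

Total: 12 steps. Longest linear sequence: 8 steps (9 → 10 → 11 → 13 → 14 → 15 → 16 → 18 → 19; the branch from 1 through 2, 4, 7, 8 is equally long).

**Three steps most likely to fail, with fallbacks**

Step 11 (twofold C–H insertion). The carbene flanked by two alkoxy groups is hindered, and the very electron-rich benzylic ethers may lower the selectivity at C3 and C3′. Because the two centres are set independently, the minor enantiomer of 18 is depleted and the mixed diastereomers are removed by chromatography, but low conversion at the hindered site would still sink the step. Fallback: close the rings one after the other, starting from diketone 15. Hydrazine hydrate in ethanol at 70 °C condenses only with the less hindered ketone on the central ring and gives the mono-hydrazone F1. MnO2 turns it into the mono-diazo compound F2, and Rh2(R-PTAD)4 closes ring 1 to the cis-dihydrobenzofuran ketone F3. The remaining hindered ketone is then converted under the conditions of step 10 into the hydrazone F4 and oxidised with MnO2 to the diazo compound F5. Ring 2 is closed with a chiral dirhodium tetracarboxylate optimised separately for this hindered carbene, which gives 18, where the route is rejoined.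

Step 10 (bis-hydrazone). The ketone between two ortho alkoxy groups may not condense with hydrazine. Fallback: starting from 15, both carbonyl groups are converted with Lawesson's reagent (toluene, 90 °C) into thiocarbonyl groups to give the bis-thioketone F6. Thioketones are far more reactive toward nitrogen nucleophiles, and hydrazine hydrate in THF at room temperature replaces sulfur to give 16, where the route is rejoined.

Step 12 (tenfold demethylation with epimerisation). BBr3 may degrade the ionisable dihydrofurans or the electron-rich stilbene, loss of the C3 hydrogen from the opened cation could erode the configuration at C3, and cis isomers may remain. Fallback: separate the stereochemical correction from the deprotection and change the ether cleavage from Lewis-acid to nucleophilic, starting from 18. TFA (5 vol %) in CH2Cl2 at 0 °C equilibrates both rings to the all-trans deca-O-methyl derivative of the target, F7. F7 is then demethylated by SN2 attack of sodium ethanethiolate (NaSEt, excess) in DMF at 140 °C, and acidic work-up gives 19.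

**Further compounds**

F1 | step 11 | mono-hydrazone of 15 at the central-ring ketone | COc1ccc(/C=C/c2cc(OCc3cc(C(=NN)c4cc(OC)cc(OC)c4)c(OCc4ccc(OC)cc4OC)cc3OC)c(C(=O)c3cc(OC)cc(OC)c3)c(OC)c2)c(OC)c1
F2 | step 11 | mono-diazo compound from F1 | COc1ccc(/C=C/c2cc(OCc3cc(C(=[N+]=[N-])c4cc(OC)cc(OC)c4)c(OCc4ccc(OC)cc4OC)cc3OC)c(C(=O)c3cc(OC)cc(OC)c3)c(OC)c2)c(OC)c1
F3 | step 11 | ketone with ring 1 closed, cis-(2S,3R)-2-(2,4-dimethoxyphenyl)-3-(3,5-dimethoxyphenyl)-6-methoxy-2,3-dihydrobenzofuran-5-ylmethyl ether of 8 | COc1cc(OC)cc([C@@H]2c3cc(COc5cc(/C=C/c6ccc(OC)cc6OC)cc(OC)c5C(=O)c4cc(OC)cc(OC)c4)c(OC)cc3O[C@@H]2c2ccc(OC)cc2OC)c1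
F4 | step 11 | hydrazone of F3 | COc1cc(OC)cc([C@@H]2c3cc(COc5cc(/C=C/c6ccc(OC)cc6OC)cc(OC)c5C(=NN)c4cc(OC)cc(OC)c4)c(OC)cc3O[C@@H]2c2ccc(OC)cc2OC)c1
F5 | step 11 | diazo compound from F4 | COc1cc(OC)cc([C@@H]2c3cc(COc5cc(/C=C/c6ccc(OC)cc6OC)cc(OC)c5C(=[N+]=[N-])c4cc(OC)cc(OC)c4)c(OC)cc3O[C@@H]2c2ccc(OC)cc2OC)c1
F6 | step 10 | bis-thioketone of 15 (both C=O replaced by C=S) | COc1ccc(/C=C/c2cc(OCc3cc(C(=S)c4cc(OC)cc(OC)c4)c(OCc4ccc(OC)cc4OC)cc3OC)c(C(=S)c3cc(OC)cc(OC)c3)c(OC)c2)c(OC)c1
F7 | step 12 | (2R,3R,2′R,3′R)-deca-O-methyl derivative of the target (both rings trans) | COc1cc(OC)cc([C@@H]2c3cc([C@@H]4Oc5cc(/C=C/c6ccc(OC)cc6OC)cc(OC)c5[C@H]4c4cc(OC)cc(OC)c4)c(OC)cc3O[C@H]2c2ccc(OC)cc2OC)c1
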